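Ring B (C5=C6–C7–C8–C9–C10, eudesmane numbering) is read as the 8,9-dihydro form of an alkyne–diene [4+2] adduct. C5=C6 is the former alkyne, and quaternary C10 and allylic C7 are the former diene termini. One rhodium-catalysed intramolecular cycloaddition of an acyclic dienyne forms C5–C10 and C6–C7, closes rings A and B, and sets C10 and C7. The precursor holds a terminal alkyne on C4 and a (7E,9Z)-diene on C1. The cis pair C10-methyl/C7-hydroxyisopropyl stems from the two outer diene substituents, and allylic strain at C1 selects the diene face. Two lithiation–borylations and a Zweifel olefination assemble this precursor from five small building blocks.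

Key step: step 15

Remark: eudesmane numbering is used throughout (ring A = C1–C5 and C10, ring B = C5–C10, C11 = carbinol carbon, C1′ = benzylic carbon). Abbreviations: Cb = N,N-diisopropylcarbamoyl, pin = pinacolato, TES = triethylsilyl, TMS = trimethylsilyl. (R)-β-Citronellene and (−)-sparteine are assumed to be commercial in high enantiomeric purity.

Step 1
Reactants: 1 1,3,5-trimethoxybenzene
Product: 3 2-(2,4,6-trimethoxyphenyl)-4,4,5,5-tetramethyl-1,3,2-dioxaborolane, via 2,4,6-trimethoxyphenyllithium 2 (not isolated)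
Conditions: n-BuLi, THF, 0 °C to rt; i-PrOBpin, −78 °C to rt; aq. NH4Cl
Reagents that add atoms: 2-isopropoxy-4,4,5,5-tetramethyl-1,3,2-dioxaborolane CC(C)OB1OC(C)(C)C(C)(C)O1
Why: Directed ortho-lithiation between two methoxy groups and trapping of the aryllithium with an alkoxyboronate is the standard borylation of electron-rich arenes.

Step 2
Reactants: 4 3-methylbutan-1-ol
Product: 5 3-methylbutyl N,N-diisopropylcarbamate
Conditions: i-Pr2NC(O)Cl, Et3N, CH2Cl2, reflux
Reagents that add atoms: N,N-diisopropylcarbamoyl chloride CC(C)N(C(C)C)C(=O)Cl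
Why: Carbamoylation of the primary alcohol installs the group that later directs the lithiation and leaves in the 1,2-metallate rearrangement.

Step 3
Reactants: 5 3-methylbutyl N,N-diisopropylcarbamate; 3 aryl pinacol boronate
Product: 8 (R)-2-[3-methyl-1-(2,4,6-trimethoxyphenyl)butyl]-4,4,5,5-tetramethyl-1,3,2-dioxaborolane, via lithiated carbamate 6 (not isolated), via boronate complex 7 (not isolated)
Conditions: s-BuLi, (−)-sparteine, Et2O, −78 °C; 3, −78 °C; MgBr2·OEt2, then 35 °C; aq. NH4Cl
Reagents that add atoms: none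
Why: Lithiation–borylation: (−)-sparteine-mediated asymmetric deprotonation removes the pro-S hydrogen, carbanion 6 adds to boron with retention and the aryl group migrates with inversion at carbon (1,2-metallate rearrangement), which sets C1′ as drawn.

Step 4
Reactants: 9 (R)-β-citronellene
Product: 11 (R)-4-methylhex-5-en-1-ol, via (R)-4-methylhex-5-enal 10 (not isolated)
Conditions: O3 (1 equiv), CH2Cl2/MeOH, −78 °C; NaBH4, −78 °C to rt
Reagents that add atoms: ozone [O-][O+]=O
Why: Ozonolysis with reductive work-up cleaves the electron-rich trisubstituted alkene well before the vinyl group, and C4 is taken unchanged from the chiral pool.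

Step 5
Reactants: 11 (R)-4-methylhex-5-en-1-ol
Product: 12 (R)-4-methylhex-5-en-1-yl N,N-diisopropylcarbamate
Conditions: i-Pr2NC(O)Cl, Et3N, CH2Cl2, reflux
Reagents that add atoms: N,N-diisopropylcarbamoyl chloride CC(C)N(C(C)C)C(=O)Cl
Why: Carbamoylation of the primary alcohol at C1 prepares the second lithiation–borylation and gives a group that is stable to bromine and to amide bases.

Step 6
Reactants: 12 (R)-4-methylhex-5-en-1-yl N,N-diisopropylcarbamate
Product: 13 (4R,5RS)-5,6-dibromo-4-methylhexyl N,N-diisopropylcarbamate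
Conditions: Br2, CH2Cl2, −78 to 0 °C
Reagents that add atoms: bromine BrBr
Why: Electrophilic anti addition of bromine to the only alkene prepares the alkyne, and the new C5 centre (mixture) is erased in step 7.

Step 7
Reactants: 13 (4R,5RS)-5,6-dibromo-4-methylhexyl N,N-diisopropylcarbamate
Product: 15 (R)-4-methyl-6-(trimethylsilyl)hex-5-yn-1-yl N,N-diisopropylcarbamate, via lithium acetylide 14 (not isolated)
Conditions: LDA (3.5 equiv), THF, −78 to 0 °C; TMSCl, −78 °C to rt
Reagents that add atoms: chlorotrimethylsilane C[Si](C)(C)Cl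
Why: Twofold E2 dehydrobromination gives the terminal alkyne as its lithium acetylide 14, which is silylated in the same flask, and the low temperature should keep the propargylic C4–H and thus the stereocentre untouched.

Step 8
Reactants: 15 (R)-4-methyl-6-(trimethylsilyl)hex-5-yn-1-yl N,N-diisopropylcarbamate; 8 (R)-benzylic pinacol boronate
Product: 18 2-[(3R,6R,7S)-3,9-dimethyl-7-(2,4,6-trimethoxyphenyl)-1-(trimethylsilyl)dec-1-yn-6-yl]-4,4,5,5-tetramethyl-1,3,2-dioxaborolane, via lithiated carbamate 16 (not isolated), via boronate complex 17 (not isolated)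
Conditions: s-BuLi, (−)-sparteine, Et2O, −78 °C; 8, −78 °C; MgBr2·OEt2, then 35 °C; aq. NH4Cl
Reagents that add atoms: none
Why: Second lithiation–borylation: (−)-sparteine again fixes the configuration of carbanion 16 (reagent control), the benzylic C1′ group migrates from boron to C1 with retention at C1′ and inversion at C1, and this sets the C1/C1′ pair.

Step 9
Reactants: 19 2-methylbut-3-yn-2-ol
Product: 20 triethyl[(2-methylbut-3-yn-2-yl)oxy]silane
Conditions: TESOTf, 2,6-lutidine, CH2Cl2, 0 °C
Reagents that add atoms: triethylsilyl trifluoromethanesulfonate CC[Si](CC)(CC)OS(=O)(=O)C(F)(F)F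
Why: Silylation with the triflate protects the hindered tertiary alcohol against the organometallic steps that follow.

Step 10
Reactants: 20 triethyl[(2-methylbut-3-yn-2-yl)oxy]silane
Product: 22 (E)-triethyl[(4-iodo-2-methylbut-3-en-2-yl)oxy]silane, via alkenylzirconocene chloride 21 (not isolated)
Conditions: Cp2Zr(H)Cl, CH2Cl2, rt; I2, 0 °C
Reagents that add atoms: iodine II
Why: Hydrozirconation adds H and Zr syn with zirconium at the terminal carbon, and iodinolysis with retention gives the E-vinyl iodide.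

Step 11
Reactants: 22 (E)-triethyl[(4-iodo-2-methylbut-3-en-2-yl)oxy]silane; 23 propyne
Product: 24 (E)-triethyl[(2-methylhept-3-en-5-yn-2-yl)oxy]silane
Conditions: PdCl2(PPh3)2 (cat.), CuI (cat.), i-Pr2NH, THF, 0 °C to rt
Reagents that add atoms: none
Why: Sonogashira coupling through zerovalent palladium and the copper acetylide joins C8 to C9 with retention of the E geometry.

Step 12
Reactants: 24 (E)-triethyl[(2-methylhept-3-en-5-yn-2-yl)oxy]silane
Product: 26 triethyl{[(3E,5E)-6-iodo-2-methylhepta-3,5-dien-2-yl]oxy}silane, via dienylzirconocene chloride 25 (not isolated)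
Conditions: Cp2Zr(H)Cl, THF, rt to 40 °C; I2, −78 °C
Reagents that add atoms: iodine II
Why: Syn hydrozirconation takes the alkyne in preference to the hindered alkene and places zirconium next to the small methyl group, so that iodinolysis with retention gives the iodide with iodine trans to C8.

Step 13
Reactants: 26 triethyl{[(3E,5E)-6-iodo-2-methylhepta-3,5-dien-2-yl]oxy}silane; 18 secondary pinacol boronate
Product: 30 (3E,5Z,7R,10R)-2,6,10-trimethyl-7-[(1S)-3-methyl-1-(2,4,6-trimethoxyphenyl)butyl]-12-(trimethylsilyl)dodeca-3,5-dien-11-yn-2-yl triethylsilyl ether, via dienyllithium 27 (not isolated), via boronate complex 28 (not isolated), via β-iodo boronic ester 29 (not isolated)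
Conditions: 26, t-BuLi, Et2O, −78 °C; 18, THF, −78 to 0 °C; I2, THF, −78 °C; NaOMe, MeOH, −78 °C to rt
Reagents that add atoms: none
Why: Zweifel olefination: dienyllithium 27 adds to boron, iodine triggers migration of C1 to C10 with retention at C1 and anti to the iodonium, and anti elimination of boron and iodine from 29 inverts the alkene geometry, so that C1 ends cis to C8 (9Z in eudesmane numbering).

Step 14
Reactants: 30 bis-silylated dienyne
Product: 31 (3E,5Z,7R,10R)-2,6,10-trimethyl-7-[(1S)-3-methyl-1-(2,4,6-trimethoxyphenyl)butyl]dodeca-3,5-dien-11-yn-2-ol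
Conditions: TBAF, THF, 0 °C to rt
Reagents that add atoms: none
Why: Fluoride cleaves the alkynyl C–Si bond and the tertiary O–Si bond in one desilylation under conditions that leave the acid-sensitive dienyl carbinol intact.

Step 15
Reactants: 31 (7E,9Z)-dienyne with free alkyne and free C11 alcohol
Product: 33 (1R,4R,7S,10R)-1-[(1S)-3-methyl-1-(2,4,6-trimethoxyphenyl)butyl]eudesma-5,8-dien-11-ol, via rhodacyclopentene 32 (not isolated)
Conditions: [RhCl(C8H14)2]2 (5 mol %), P[OCH(CF3)2]3 (20 mol %), THF, 0.01 M, 60 °C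
Reagents that add atoms: none
Why: Monovalent rhodium binds the terminal alkyne and the proximal C9=C10 alkene and couples them oxidatively to rhodacyclopentene 32 of trivalent rhodium (C5–C10 bond), the C9–Rh bond slides over the vinyl group as an allyl unit to C7, and reductive elimination makes C6–C7, which is the known rhodium-catalysed intramolecular [4+2] cycloaddition of dienynes. Ring A closes as a 6-exo-dig attack of C10 on C5 through the four-carbon tether C1–C4, and ring B closes by reductive elimination from the seven-membered rhodacycle, formally the six-membered ring of a Diels–Alder addition. The addition is suprafacial on the diene, so the two outer substituents, the C10 methyl (the 9Z geometry puts the tether inside) and the C7 hydroxyisopropyl group (7E), end cis, which sets C7 relative to C10. C10 is set relative to C1 by 1,3-allylic strain: because C8 is cis to C1, H1 must lie in the diene plane, C2 and the aryl-bearing C1′ lie on opposite faces, and the alkyne can only reach the face that puts the C1 side chain cis to the C10 methyl. The step needs chemoselectivity for cycloaddition over alkyne oligomerisation and over a 1,5-hydrogen shift of the Z-diene, which high dilution, the electron-poor phosphite ligand and a temperature far below that of the thermal reaction should secure, and 32 has no β-hydrogen on an sp3 carbon that could divert it. The stepwise metallacycle path also avoids the strained concerted transition state that an inside tether would impose.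

Step 16
Reactants: 33 eudesma-5,8-dien-11-ol
Product: 34 (1R,4R,7S,10R)-1-[(1S)-3-methyl-1-(2,4,6-trimethoxyphenyl)butyl]eudesm-5-en-11-ol
Conditions: 2-nitrobenzenesulfonohydrazide (excess), Et3N, CH2Cl2/i-PrOH, rt
Reagents that add atoms: none
Why: Diimide reduction transfers two hydrogens in a concerted syn fashion and takes the cis-disubstituted C8=C9 alkene far faster than the trisubstituted C5=C6 alkene that is flanked by quaternary C10 and branched C4.

Step 17
Reactants: 34 eudesm-5-en-11-ol with trimethoxyphenyl group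
Product: 39 (1R,4R,7S,10R)-1-[(1S)-1-(3,5-diformyl-2,4,6-trimethoxyphenyl)-3-methylbutyl]eudesm-5-en-11-ol, via aryllithium alkoxide 35 (not isolated), via mono-adduct 36 (not isolated), via lithiated mono-adduct 37 (not isolated), via bis-adduct 38 (not isolated)
Conditions: n-BuLi (2.2 equiv), TMEDA, THF, 0 °C; DMF (1.1 equiv), −78 to 0 °C; n-BuLi (1.3 equiv), 0 °C; DMF (3 equiv), −78 °C to rt; aq. NH4Cl
Reagents that add atoms: N,N-dimethylformamide CN(C)C=O
Why: Directed ortho-metallation and formylation run twice in one flask: each remaining aryl C–H lies between two methoxy groups, and the lithium α-amino alkoxide 36 formed from DMF masks the first aldehyde during the second lithiation.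

Step 18
Reactants: 39 diformyl trimethyl ether
Product: 40 target CNP0108656.4
Conditions: NaSEt (excess), DMF, 110 °C; cold 1 M HCl to pH 3
Reagents that add atoms: none
Why: Nucleophilic (SN2) cleavage of aryl methyl ethers by thiolate is helped by the two formyl groups that make each aryloxide a good leaving group, and the basic medium spares the tertiary alcohol and the C5=C6 alkene.

Compound list
1 | 1,3,5-trimethoxybenzene | COc1cc(OC)cc(OC)c1 | starting material
2 | 2,4,6-trimethoxyphenyllithium (not isolated) | [Li]c1c(OC)cc(OC)cc1OC | intermediate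
3 | 2-(2,4,6-trimethoxyphenyl)-4,4,5,5-tetramethyl-1,3,2-dioxaborolane | COc1cc(OC)c(B2OC(C)(C)C(C)(C)O2)c(OC)c1 | intermediate
4 | 3-methylbutan-1-ol | CC(C)CCO | starting material
5 | 3-methylbutyl N,N-diisopropylcarbamate | CC(C)CCOC(=O)N(C(C)C)C(C)C | intermediate
6 | (S)-1-lithio-3-methylbutyl N,N-diisopropylcarbamate, sparteine complex (not isolated) | CC(C)C[C@@H](OC(=O)N(C(C)C)C(C)C)[Li] | intermediate
7 | lithium boronate complex from 6 and 3 (not isolated) | [Li+].CC(C)C[C@@H](OC(=O)N(C(C)C)C(C)C)[B-]1(c2c(OC)cc(OC)cc2OC)OC(C)(C)C(C)(C)O1 | intermediate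
8 | (R)-2-[3-methyl-1-(2,4,6-trimethoxyphenyl)butyl]-4,4,5,5-tetramethyl-1,3,2-dioxaborolane | CC(C)C[C@H](c1c(OC)cc(OC)cc1OC)B1OC(C)(C)C(C)(C)O1 | intermediate
9 | (R)-β-citronellene, (3R)-3,7-dimethylocta-1,6-diene | C=C[C@H](C)CCC=C(C)C | starting material
10 | (R)-4-methylhex-5-enal (not isolated) | C=C[C@H](C)CCC=O | intermediate
11 | (R)-4-methylhex-5-en-1-ol | C=C[C@H](C)CCCO | intermediate
12 | (R)-4-methylhex-5-en-1-yl N,N-diisopropylcarbamate | C=C[C@H](C)CCCOC(=O)N(C(C)C)C(C)C | intermediate
13 | (4R,5RS)-5,6-dibromo-4-methylhexyl N,N-diisopropylcarbamate | BrCC(Br)[C@H](C)CCCOC(=O)N(C(C)C)C(C)C | intermediate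
14 | lithium acetylide of (R)-4-methylhex-5-yn-1-yl N,N-diisopropylcarbamate (not isolated) | [Li]C#C[C@H](C)CCCOC(=O)N(C(C)C)C(C)C | intermediate
15 | (R)-4-methyl-6-(trimethylsilyl)hex-5-yn-1-yl N,N-diisopropylcarbamate | C[Si](C)(C)C#C[C@H](C)CCCOC(=O)N(C(C)C)C(C)C | intermediate
16 | (1S,4R)-1-lithio-4-methyl-6-(trimethylsilyl)hex-5-yn-1-yl N,N-diisopropylcarbamate, sparteine complex (not isolated) | C[Si](C)(C)C#C[C@H](C)CC[C@@H](OC(=O)N(C(C)C)C(C)C)[Li] | intermediate
17 | lithium boronate complex from 16 and 8 (not isolated) | [Li+].C[Si](C)(C)C#C[C@H](C)CC[C@@H](OC(=O)N(C(C)C)C(C)C)[B-]1([C@H](CC(C)C)c2c(OC)cc(OC)cc2OC)OC(C)(C)C(C)(C)O1 | intermediate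
18 | 2-[(3R,6R,7S)-3,9-dimethyl-7-(2,4,6-trimethoxyphenyl)-1-(trimethylsilyl)dec-1-yn-6-yl]-4,4,5,5-tetramethyl-1,3,2-dioxaborolane (boron on C1) | CC(C)C[C@H](c1c(OC)cc(OC)cc1OC)[C@H](B1OC(C)(C)C(C)(C)O1)CC[C@@H](C)C#C[Si](C)(C)C | intermediate
19 | 2-methylbut-3-yn-2-ol | C#CC(C)(C)O | starting material
20 | triethyl[(2-methylbut-3-yn-2-yl)oxy]silane | C#CC(C)(C)O[Si](CC)(CC)CC | intermediate
21 | (E)-alkenylzirconocene chloride from 20 (not isolated, Cp rings drawn σ-bound) | Cl[Zr](/C=C/C(C)(C)O[Si](CC)(CC)CC)(C1C=CC=C1)C1C=CC=C1 | intermediate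
22 | (E)-triethyl[(4-iodo-2-methylbut-3-en-2-yl)oxy]silane | I/C=C/C(C)(C)O[Si](CC)(CC)CC | intermediate
23 | propyne | CC#C | starting material
24 | (E)-triethyl[(2-methylhept-3-en-5-yn-2-yl)oxy]silane | CC#C/C=C/C(C)(C)O[Si](CC)(CC)CC | intermediate
25 | dienylzirconocene chloride from 24, Zr on C10 and trans to C8 (not isolated, Cp rings drawn σ-bound) | C/C(=C\C=C\C(C)(C)O[Si](CC)(CC)CC)[Zr](Cl)(C1C=CC=C1)C1C=CC=C1 | intermediate
26 | triethyl{[(3E,5E)-6-iodo-2-methylhepta-3,5-dien-2-yl]oxy}silane | C/C(I)=C\C=C\C(C)(C)O[Si](CC)(CC)CC | intermediate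
27 | dienyllithium from 26 (not isolated) | C/C([Li])=C\C=C\C(C)(C)O[Si](CC)(CC)CC | intermediate
28 | lithium boronate complex from 27 and 18 (not isolated) | [Li+].CC(C)C[C@H](c1c(OC)cc(OC)cc1OC)[C@H]([B-]1(/C(C)=C/C=C/C(C)(C)O[Si](CC)(CC)CC)OC(C)(C)C(C)(C)O1)CC[C@@H](C)C#C[Si](C)(C)C | intermediate
29 | β-iodo boronic ester, boron on C10 and iodine on C9 (not isolated; one of the two iodonium-face isomers is drawn, both collapse to the same alkene) | CC(C)C[C@H](c1c(OC)cc(OC)cc1OC)[C@H]([C@](C)(B1OC(C)(C)C(C)(C)O1)[C@@H](I)/C=C/C(C)(C)O[Si](CC)(CC)CC)CC[C@@H](C)C#C[Si](C)(C)C | intermediate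
30 | (3E,5Z,7R,10R)-2,6,10-trimethyl-7-[(1S)-3-methyl-1-(2,4,6-trimethoxyphenyl)butyl]-12-(trimethylsilyl)dodeca-3,5-dien-11-yn-2-yl triethylsilyl ether | CC(C)C[C@H](c1c(OC)cc(OC)cc1OC)[C@H](/C(C)=C\C=C\C(C)(C)O[Si](CC)(CC)CC)CC[C@@H](C)C#C[Si](C)(C)C | intermediate
31 | (3E,5Z,7R,10R)-2,6,10-trimethyl-7-[(1S)-3-methyl-1-(2,4,6-trimethoxyphenyl)butyl]dodeca-3,5-dien-11-yn-2-ol | CC(C)C[C@H](c1c(OC)cc(OC)cc1OC)[C@H](/C(C)=C\C=C\C(C)(C)O)CC[C@@H](C)C#C | intermediate
32 | rhodacyclopentene Rh–C6=C5–C10–C9 fused to ring A, other ligands omitted (not isolated) | CC(C)C[C@H](c1c(OC)cc(OC)cc1OC)[C@H]1CC[C@@H](C)C2=C[Rh][C@H](/C=C/C(C)(C)O)[C@@]21C | intermediate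
33 | (1R,4R,7S,10R)-1-[(1S)-3-methyl-1-(2,4,6-trimethoxyphenyl)butyl]eudesma-5,8-dien-11-ol | CC(C)C[C@H](c1c(OC)cc(OC)cc1OC)[C@H]1CC[C@@H](C)C2=C[C@@H](C(C)(C)O)C=C[C@@]21C | intermediate
34 | (1R,4R,7S,10R)-1-[(1S)-3-methyl-1-(2,4,6-trimethoxyphenyl)butyl]eudesm-5-en-11-ol | CC(C)C[C@H](c1c(OC)cc(OC)cc1OC)[C@H]1CC[C@@H](C)C2=C[C@@H](C(C)(C)O)CC[C@@]21C | intermediate
35 | C11 lithium alkoxide of 34 lithiated at one free aryl position (not isolated) | CC(C)C[C@H](c1c(OC)c([Li])c(OC)cc1OC)[C@H]1CC[C@@H](C)C2=C[C@@H](C(C)(C)O[Li])CC[C@@]21C | intermediate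
36 | mono-adduct of 35 to DMF, lithium α-(dimethylamino) alkoxide (not isolated) | CC(C)C[C@H](c1c(OC)c(C(O[Li])N(C)C)c(OC)cc1OC)[C@H]1CC[C@@H](C)C2=C[C@@H](C(C)(C)O[Li])CC[C@@]21C | intermediate
37 | 36 lithiated at the last free aryl position (not isolated) | CC(C)C[C@H](c1c(OC)c(C(O[Li])N(C)C)c(OC)c([Li])c1OC)[C@H]1CC[C@@H](C)C2=C[C@@H](C(C)(C)O[Li])CC[C@@]21C | intermediate
38 | bis-adduct to DMF (not isolated) | CC(C)C[C@H](c1c(OC)c(C(O[Li])N(C)C)c(OC)c(C(O[Li])N(C)C)c1OC)[C@H]1CC[C@@H](C)C2=C[C@@H](C(C)(C)O[Li])CC[C@@]21C | intermediate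
39 | (1R,4R,7S,10R)-1-[(1S)-1-(3,5-diformyl-2,4,6-trimethoxyphenyl)-3-methylbutyl]eudesm-5-en-11-ol | CC(C)C[C@H](c1c(OC)c(C=O)c(OC)c(C=O)c1OC)[C@H]1CC[C@@H](C)C2=C[C@@H](C(C)(C)O)CC[C@@]21C | intermediate
40 | CNP0108656.4, (1R,4R,7S,10R)-1-[(1S)-1-(3,5-diformyl-2,4,6-trihydroxyphenyl)-3-methylbutyl]eudesm-5-en-11-ol | CC(C)C[C@H](c1c(O)c(C=O)c(O)c(C=O)c1O)[C@H]1CC[C@@H](C)C2=C[C@@H](C(C)(C)O)CC[C@@]21C | target

Total step count: 18
Longest linear sequence: 11 steps (steps 4, 5, 6, 7, 8, 13, 14, 15, 16, 17, 18)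

Steps most likely to fail

1. Step 15.
- What may go wrong: oligomerisation or vinylidene formation at the free terminal alkyne, or no oxidative coupling at the hindered trisubstituted C9=C10 alkene.
- Fallback: it sets out from 30 and keeps both silyl groups.
- Zerovalent nickel is the other known catalyst type for intramolecular dienyne [4+2] cycloaddition, and it prefers silyl-capped alkynes. Ni(cod)2 with P(O-2-biphenylyl)3 in THF at 25–60 °C should give the 6-trimethylsilyl derivative of the TES ether of 33 F1.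
- Diimide should then reduce only C8=C9, since C5=C6 is now tetrasubstituted, to the 6-trimethylsilyl derivative of the TES ether of 34 F2.
- Excess TBAF in THF/DMSO at 80 °C should cleave the TES ether. The freed C11 alkoxide then attacks the neighbouring silicon (1,4 carbon-to-oxygen silyl shift), which also breaks the vinyl C–Si bond.
- The sequence comes back to the route at 34.

2. Step 13.
- What may go wrong: slow formation of the boronate complex at the hindered C1 boronate, or attack of iodine at the remote diene terminus C7, which would erode the 9Z geometry.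
- Fallback: it sets out from 18 and builds the diene only after the olefination, so that the boronate complex carries an isolated alkene.
- Commercial but-2-yn-1-ol is silylated (TBSCl, imidazole) to tert-butyl(but-2-yn-1-yloxy)dimethylsilane F3.
- Hydrozirconation and iodinolysis of F3 give (E)-tert-butyl[(3-iodobut-2-en-1-yl)oxy]dimethylsilane F4.
- Lithiation of F4 (t-BuLi) and Zweifel olefination with 18 should give the (9Z)-allylic silyl ether F5.
- TBAF frees the (9Z)-allylic alcohol with terminal alkyne F6.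
- MnO2 oxidises F6 to the (9Z)-enal F7.
- A Wittig reaction with Ph3P=CHC(O)CH3 gives the (7E,9Z)-dienone F8.
- MeLi (excess, THF, −78 °C) adds 1,2 to the ketone, which comes back to the route at 31.

3. Step 17.
- What may go wrong: incomplete second lithiation, or addition of n-BuLi to the masked first aldehyde, which would leave mono-formylated material.
- Fallback: it sets out from 34 and replaces C–H lithiation by halogen–metal exchange.
- NBS (2 equiv, MeCN, −20 °C) should brominate the two very electron-rich aryl positions before the hindered alkene, to give the 3,5-dibromo-2,4,6-trimethoxyphenyl compound F9.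
- MeLi (1 equiv, for the alcohol), then t-BuLi (4 equiv, THF, −78 °C) and DMF, give the dialdehyde, which comes back to the route at 39.

Further compounds
F1 | step 15 | 6-trimethylsilyl derivative of the TES ether of 33 (same spatial arrangement at all centres) | CC(C)C[C@H](c1c(OC)cc(OC)cc1OC)[C@H]1CC[C@@H](C)C2=C([Si](C)(C)C)[C@@H](C(C)(C)O[Si](CC)(CC)CC)C=C[C@@]21C
F2 | step 15 | 6-trimethylsilyl derivative of the TES ether of 34 (same spatial arrangement at all centres) | CC(C)C[C@H](c1c(OC)cc(OC)cc1OC)[C@H]1CC[C@@H](C)C2=C([Si](C)(C)C)[C@@H](C(C)(C)O[Si](CC)(CC)CC)CC[C@@]21C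
F3 | step 13 | tert-butyl(but-2-yn-1-yloxy)dimethylsilane | CC#CCO[Si](C)(C)C(C)(C)C
F4 | step 13 | (E)-tert-butyl[(3-iodobut-2-en-1-yl)oxy]dimethylsilane | C/C(I)=C\CO[Si](C)(C)C(C)(C)C
F5 | step 13 | (9Z)-allylic TBS ether with C8 as CH2OTBS and TMS-capped alkyne | CC(C)C[C@H](c1c(OC)cc(OC)cc1OC)[C@H](/C(C)=C\CO[Si](C)(C)C(C)(C)C)CC[C@@H](C)C#C[Si](C)(C)C
F6 | step 13 | (9Z)-allylic alcohol with terminal alkyne | CC(C)C[C@H](c1c(OC)cc(OC)cc1OC)[C@H](/C(C)=C\CO)CC[C@@H](C)C#C
F7 | step 13 | (9Z)-enal with C8 as CHO | CC(C)C[C@H](c1c(OC)cc(OC)cc1OC)[C@H](/C(C)=C\C=O)CC[C@@H](C)C#C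
F8 | step 13 | (7E,9Z)-dienone with C11 as methyl ketone | CC(C)C[C@H](c1c(OC)cc(OC)cc1OC)[C@H](/C(C)=C\C=C\C(C)=O)CC[C@@H](C)C#C
F9 | step 17 | (1R,4R,7S,10R)-1-[(1S)-1-(3,5-dibromo-2,4,6-trimethoxyphenyl)-3-methylbutyl]eudesm-5-en-11-ol | CC(C)C[C@H](c1c(OC)c(Br)c(OC)c(Br)c1OC)[C@H]1CC[C@@H](C)C2=C[C@@H](C(C)(C)O)CC[C@@]21C
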